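(The readings are simulated for substances that don't exist.)

In litres per mole, one number tells you how much of the X this flask holds bound once it is at rest: the hold H = ([E] + [L]) / ([X][Q]), an overall equilibrium constant. The asked flask is the elm run carried on.

all flasks: X 0.20 M; J 2.8 mM

| run | Q | remark | time |
|---|---|---|---|
| elm | 0.24 M | the very flask that is asked about, followed so far |  |
| ash | 0.48 M | run made earlier |  |
| flask | 0.240 M |  | 15 d |

- elm (time / h: E / %, L / %, X / %): 3.00: 21.8, 3.6, 76.1; 8.00: 21.4, 6.0, 72.5; 15.0: 20.9, 10.2, 69.6; 25.0: 18.7, 16.0, 66.6; 30.0: 17.7, 19.3, 64.2; 40.0: 16.2, 23.6, 61.0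
- ash (time / d: E / %, L / %, X / %): 1.04: 27.3, 25.5, 45.8; 3.00: 17.3, 50.9, 31.8; 5.00: 12.5, 62.5, 25.2; 8.00: 11.4, 68.7, 20.3; 12.0: 9.6, 71.4, 19.6; 15.0: 9.9, 71.0, 18.4

(each reading ± 0.5 percentage points)

- why nothing more happens at 15 d, or that something still does (Q has run out first / no working catalyst is left / forward and back rates have come level / all of X has reacted / it is still moving)
- amount of E at 15 d, in percent of the X charged
- amount of L at 15 d, in percent of the X charged

- the analysis behind the earlier runs scatters by 0.5 percentage points, standard deviation
- candidate steps: X + Q <-> E; X + Q <-> L; E + J <-> L + J; 2 J <-> D; J -> Z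
- the reaction counts as stopped when no species that holds the X changes by six tenths of a point or more over the second half of the time

Step 1. In the ash run, L reads 71.4% and then 71.0%, a step smaller than the scatter, so I take that flask as near rest. Each E or L has used one Q, so its last reading gives H = 13.8 L mol⁻¹.

Step 2. Now a second way, which leaves out the ash X reading. The last elm reading gives [E]/([X][Q]) = 1.66 L mol⁻¹. Scaling that by (E + L)/E from the last ash reading gives 13.5 L mol⁻¹. The two ways share the ash E and L but take their X from different flasks, and they agree, so I trust H.

Step 3. Put H on this flask, where X and Q are used one to one, and solve the quadratic: my estimate at rest is 61.7% of the X bound. E and L both form from X + Q, so I carry over the ash split between them. That gives an end of L 54.2% and E 7.55%.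

Step 4. The elm gap to that L shrinks with a half-time of 2.12 d. If that pace holds, L stands at 49.6% at half the time and 53.8% at the end, with E at 7.66%. That is a gain of 4.2 percentage points over the second half, against a stopping limit of 0.6 points, so I say the flask is still moving.

The forecast also says it is still moving, but with E 7.6% and L 52.5%, an L below mine, and it reads the ash end the same way: “so I read that as equilibrium”.

The flask gives it is still moving, with E 7.39% and L 53.5%.

    X + Q ⇌ E (K = 1.60 L mol⁻¹, k = 1.00 L mol⁻¹ h⁻¹)
    X + Q ⇌ L (K = 12.0 L mol⁻¹, k = 0.0390 L mol⁻¹ h⁻¹)
    E + J ⇌ L + J, rate k3*[J]*[E] forward; the back reaction follows from the equilibrium constant (k = 57.0 L mol⁻¹ h⁻¹)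
    2 J ⇌ D, settled at all times (K = 63000 L mol⁻¹)
    J → Z (k = 0.0330 h⁻¹)

In this flask at 15.0 d, the step between X + Q and E, taken by itself with both directions counted, has a relaxation half-life of 0.844 h, short against the 15 d of the run. At that time X stands at 39.1% and Q at 49.2% of its own charge, so H reads 13.2 L mol⁻¹. For the neighbour charged with 0.96 M of Q, the H from the ash run puts free X at 8.52% at rest, and at 15.0 d that flask holds 8.66%.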